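Numbering used throughout: indane numbering for the bicycle (C1, C2, C3, C3a, C4–C7, C7a). Ring C is C1′ (alkylidene carbon), C2′, C3′ (CMe2), C4′ (CHBr), C5′, C6′, and C8 is the methine between C1 and C1′. β is the face of the C3a methyl group.

## Analysis of the target

The target is a trans-fused hydrindane (cyclopentane C1–C3/C3a/C7a fused to cyclohexane C3a–C7a) carrying at C1 a (4-bromo-3,3-dimethylcyclohexylidene)methyl group, i.e. ring C joined through C8. The bicycle has six stereocentres: quaternary C3a (methyl β), C7a (H α, hence trans fusion), C4 (equatorial β-bromide next to C3a), C7 (tertiary carbinol, hydroxyl axial and β, 1,3-diaxial to the C3a methyl), and C1/C2 (side chain and hydroxyl both α, cis to each other). Ring C adds a seventh centre, C4′ (S), and the C8=C1′ alkene is E, a geometry defined only relative to the remote C4′–Br and the gem-dimethyl group. Both bromides are secondary and neopentylic, so neither can be made by substitution without elimination or methyl migration. The tertiary alcohol is prone to retro-aldol cleavage and dehydration whenever C1 or C4 is a carbonyl. The hard parts are three contiguous centres (C3a, C7a, C7), two of them fully substituted; a bromide next to a quaternary carbon; and the geometry of an alkylidenecyclohexane whose ring arms differ only at a distance. The route rests on the 1,4-relationship of C4 and C7: C4–C5–C6–C7 with the C7 methyl is the skeleton of 2-methylfuran. Its oxidative opening gives a Z-enedione that supplies the C4 carbonyl (later the bromide), the C7 ketone (later the carbinol) and a cis alkene that lets C7a close the ring.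

## Retrosynthetic reasoning

The target 38 is traced to its C7 trimethylsilyl ether 37. Nothing else changes; the silyl group is there because the tertiary hydroxyl must pass a basic olefination and a Lewis-acid cyclisation.

In 37 the C1–C2 bond is cut, opening the five-membered ring to aldehyde 36. An intramolecular carbonyl-ene reaction forming this bond closes the ring, creates C1 and C2, and moves the double bond from C1=C8 to C8=C1′ by passing the C1′ hydrogen to oxygen on the face where C2 bonds to C1. The E/Z problem is thereby exchanged for the configuration of one sp3 carbon of ring C. The forward step must attack C1 on the face that puts the side chain α and must stay concerted.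

The C1=C8 double bond of 36 (through amide 35) is cut next, giving aldehyde 20 and sulfone 34. The cut is convergent, uses the formyl group that the key step places on C7a, and keeps the two bromides in separate halves until late. The olefination must give the E alkene at an aldehyde flanked by two fully substituted carbons.

Aldehyde 20 goes back through hydroxy amide 19 to the trans-fused lactone 18, and 18 through alkenyl bromide 17 and enol triflate 16 to the enone lactones 14 and 13, the reduced and lactonised form of aldol 11. The C4–Br bond is not disconnected to an alcohol, because substitution next to C3a is not viable, but to an alkenyl bromide that takes up hydrogen by hydrogen-atom transfer. The C1/C2 lactone holds the ring in one chair for that step, tells C1 from C2, and removes the enone before a sulfone anion is used.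

In 11 the C7–C7a bond is cut; this is the key disconnection. It leaves an aldehyde whose α-carbon is C7a and the Z-enedione 9, which is the oxidised form of the furan in 8. This is the one ring bond whose formation sets both centres next to the quaternary carbon while both oxygens arrive in the right oxidation state. The forward step must cyclise faster than the enedione isomerises and must select one face of C7a and one face of the C7 ketone.

Aldehyde ester 8 arises by cleaving the C1–C2 bond of α-ketol 7, which derives from cyclopentanone 5. The two arms on the quaternary carbon of 8 are the two halves of a five-membered ring. That ring is only a vehicle for making the quaternary centre by conjugate addition. The cost is that its C1–C2 bond is sacrificed and re-formed at the end with ring C in place. Ketone 5 is cut at the furyl–C3a bond to 2-methylfuran 1 and enone 2.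

Sulfone 34 is traced through alcohol 31 to the cis ester 30, and from there to its C1′ epimer 28, which comes from imide 27. In 27 the C4′–H bond is disconnected (alkenyl bromide 26, enol triflate 25, enol silane 24). Enol silane 24 is the Diels–Alder adduct of diene 22 (from enone 21) and acrylimide 23. The auxiliary fixes C1′, C1′ directs the hydrogen-atom transfer that creates C4′, and C1′, being α to an ester, is then inverted so the information rests in the non-epimerisable C4′–Br.

## Alternatives that were turned down

Alternative 1: The bonds C3a–C7a, C2–C3 and C1–C2 are cut together, leading to an acyclic 1,6-enyne with the alkyne on the C7 carbinol carbon. The forward key step is a cobalt-mediated alkyne–alkene–carbonyl [2+2+1] cycloaddition that gives the bicyclic enone A1.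
- For it: two rings, three C–C bonds and the quaternary C3a form in one step, with oxygen already at C2, C4 and C7. On bonds formed per step it is stronger than the chosen route.
- Against it: C7a is sp2 in A1, so the trans ring-fusion hydrogen and the C1 side chain must be added afterwards, and protonation of a hydrindanone enolate tends to give the cis fusion. The C3a configuration depends on induction from C4 and C7 during the cyclisation. The C4 oxygen still has to be turned into bromide by the carbonyl/alkenyl bromide/hydrogen-atom detour. The side chain would have to arrive as a preformed alkenyl nucleophile of defined geometry, so the alkylidene problem is untouched.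
- In its place the chosen route offers C7a made as an sp3 centre together with C7, and an alkene geometry fixed by hydrogen transfer.

Alternative 2: The bonds C7a–C1 and C3a–C3 are cut, leading to a 4-hydroxycyclohexenone, a ring-C alkenylmagnesium reagent and an α-haloacetate. In the forward key step the magnesium alkoxide directs the alkenyl group to C7a syn to oxygen and the enolate is alkylated at C3a, giving A2.
- For it: it is the most convergent plan and the shortest on paper. The cis C7–O/C7a–C1 relationship is delivered by chelation, which is a firmer control element than the transition-state model used in the chosen aldol.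
- Against it: the alkenylmagnesium reagent has to be made and used in the presence of the secondary bromide of ring C. The enolate must be alkylated at an already substituted α-carbon, where proton transfer and O-alkylation compete. The hydroxy enone needs its own asymmetric synthesis.
- In its place the chosen route makes the quaternary centre first, under catalyst control, on a simple enone, and never exposes a C–Br bond to an organomagnesium reagent.

Alternative 3: The C7a–C1 bond is cut within a lactone tether. A prochiral cyclohexadienone whose tertiary alcohol carries a malonate ester is closed by a chiral bifunctional base onto one enone β-carbon, giving the cis-fused lactone A3.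
- For it: C7 and C7a are set catalytically from a flat, cheap precursor, and their cis relationship is enforced covalently. On that point it is stronger than the chosen route.
- Against it: C3a is still a methylene in A3, so the quaternary centre has to be built by two successive α-alkylations next to the C7a stereocentre. The five-membered ring must then be closed onto the lactone carbonyl, and the extra ester on C1 removed. The malonate adduct can revert by retro-Michael reaction.
- In its place the chosen route has C3a in hand before the ring closes and delivers C1 as a free aldehyde ready for the olefination.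

Key step: step 4

Remark on the chemistry: the sense of induction in step 1 is taken by analogy with aryl–aluminium conjugate additions; both antipodes of the ligand are available, and the one that delivers (R)-5 is used.

## Route

Step 1
Reactants: 1 2-methylfuran; 2 3-methylcyclopent-2-en-1-one
Product: 5 (R)-3-methyl-3-(5-methylfuran-2-yl)cyclopentan-1-one, via (5-methylfuran-2-yl)lithium 3 (not isolated), via dimethyl(5-methylfuran-2-yl)aluminium 4 (not isolated)
Conditions: n-BuLi, THF, 0 °C; Me2AlCl, −78 → 23 °C; then 2, Cu(OTf)2 (5 mol%), chiral sulfonate-bearing imidazolinium salt (carbene ligand precursor, 5 mol%), THF, −78 → −30 °C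
Reagents that add atoms: none
Why: Copper-catalysed asymmetric conjugate addition of an aryl(dimethyl)aluminium reagent to a β-substituted cyclopentenone; the sp2 group transfers in preference to methyl, and the chiral carbene–copper complex sets the quaternary centre (R).

Step 2
Reactants: 5 (R)-3-methyl-3-(5-methylfuran-2-yl)cyclopentan-1-one
Product: 7 (4R)-2-hydroxy-4-methyl-4-(5-methylfuran-2-yl)cyclopentan-1-one (both C2 epimers), via potassium enolate 6 (not isolated)
Conditions: KN(SiMe3)2, THF, −78 °C; 2-(phenylsulfonyl)-3-phenyloxaziridine, −78 °C; aq. NH4Cl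
Reagents that add atoms: 2-(phenylsulfonyl)-3-phenyloxaziridine, O=S(=O)(c1ccccc1)N1OC1c1ccccc1
Why: Kinetic deprotonation occurs at the methylene remote from the quaternary carbon, and the enolate is hydroxylated by the oxaziridine (Davis oxidation); the carbinol configuration is irrelevant because this carbon becomes the aldehyde.

Step 3
Reactants: 7 (4R)-2-hydroxy-4-methyl-4-(5-methylfuran-2-yl)cyclopentan-1-one
Product: 8 methyl (3R)-3-methyl-3-(5-methylfuran-2-yl)-5-oxopentanoate
Conditions: Pb(OAc)4 (1.05 equiv), MeOH/PhH (1:1), 0 °C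
Reagents that add atoms: methanol, CO
Why: Criegee-type cleavage of an α-ketol in methanol turns the ketone carbon into the methyl ester and the carbinol carbon into the aldehyde, differentiating the two arms in one operation; with one equivalent at 0 °C the ketol reacts before the furan.

Step 4
Reactants: 8 methyl (3R)-3-methyl-3-(5-methylfuran-2-yl)-5-oxopentanoate
Product: 11 methyl 2-[(1S,5R,6S)-6-formyl-5-hydroxy-1,5-dimethyl-2-oxocyclohex-3-en-1-yl]acetate, via Z-enedione 9 (not isolated), via dibenzylamine enamine 10 (not isolated)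
Conditions: mCPBA (1.0 equiv), CH2Cl2, 0 °C; then Bn2NH (20 mol%), 0 → 23 °C
Reagents that add atoms: 3-chloroperbenzoic acid, O=C(OO)c1cccc(Cl)c1
Why: The peracid adds to the 2,5-dialkylfuran and the adduct collapses to the Z-enedione 9, the furan oxygen becoming the C4 carbonyl oxygen and the peracid oxygen the C7 carbonyl oxygen; the closest known reactions are the oxidative ring opening of furans and the amine-catalysed enolexo aldol addition of keto aldehydes, here run without isolation. Dibenzylamine, with the 3-chlorobenzoic acid already present as co-acid, condenses with the aldehyde to the E-enamine 10, whose carbon C7a adds to the C7 methyl ketone, and hydrolysis returns the amine. The ring closes in the 6-enolexo-exo-trig mode, the Z alkene holding C7 within reach of C7a. C7a is controlled in a chair-like transition state with the exocyclic enamine equatorial: A(1,3) strain with the enamine hydrogen puts the C3a methyl, not the CH2CO2Me arm, axial, so the formyl group ends cis to that methyl and trans to the ester arm. C7 is controlled by the ketone oxygen, rather than its methyl group, taking the pseudo-axial site syn to the axial C3a methyl, which avoids a methyl/methyl 1,3-diaxial contact and places the hydroxyl cis to the formyl group. This kinetic model is used because equilibration through retro-aldol would not clearly favour the same isomer. The step needs the aldehyde to be the only carbon nucleophile (enolisation of the methyl ketone would give a cyclopentenone aldol) and must stop before dehydration: the secondary amine activates only the aldehyde, C4 has no α-hydrogen on the C3a side, and the temperature is kept at or below 23 °C.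

Step 5
Reactants: 11 methyl 2-[(1S,5R,6S)-6-formyl-5-hydroxy-1,5-dimethyl-2-oxocyclohex-3-en-1-yl]acetate
Product: 13 (1R,6S,10R)-10-hydroxy-6,10-dimethyl-3-oxabicyclo[4.4.0]dec-8-ene-4,7-dione, via hydroxy ester 12 (not isolated)
Conditions: NaBH4 (0.35 equiv), CH2Cl2/MeOH, −78 °C; then PPTS (cat.), PhMe, 40 °C
Reagents that add atoms: none
Why: Chemoselective borohydride reduction of the aldehyde in the presence of the hindered enone, then lactonisation of the trans-diequatorial CH2OH and CH2CO2Me arms; the trans-fused δ-lactone locks the chair with the C3a methyl axial and masks C1 and C2.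

Step 6
Reactants: 13 (1R,6S,10R)-10-hydroxy-6,10-dimethyl-3-oxabicyclo[4.4.0]dec-8-ene-4,7-dione
Product: 14 (1R,6S,10R)-6,10-dimethyl-10-(trimethylsilyloxy)-3-oxabicyclo[4.4.0]dec-8-ene-4,7-dione
Conditions: TMSOTf, 2,6-lutidine, CH2Cl2, −78 °C
Reagents that add atoms: trimethylsilyl triflate, C[Si](C)(C)OS(=O)(=O)C(F)(F)F
Why: Silylation of the tertiary alcohol with a silyl triflate and a hindered base; the ether protects C7–OH against retro-aldol cleavage and elimination in the steps that follow.

Step 7
Reactants: 14 (1R,6S,10R)-6,10-dimethyl-10-(trimethylsilyloxy)-3-oxabicyclo[4.4.0]dec-8-ene-4,7-dione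
Product: 16 (1R,6S,10R)-6,10-dimethyl-4-oxo-10-(trimethylsilyloxy)-3-oxabicyclo[4.4.0]dec-7-en-7-yl trifluoromethanesulfonate, via lithium enolate 15 (not isolated)
Conditions: LiBH(s-Bu)3 (1.05 equiv), THF, −78 °C; PhNTf2, −78 → 0 °C
Reagents that add atoms: N-phenylbis(trifluoromethanesulfonimide), O=S(=O)(N(c1ccccc1)S(=O)(=O)C(F)(F)F)C(F)(F)F
Why: Conjugate reduction of a β-unsubstituted cyclohexenone whose carbonyl is shielded by the quaternary C3a, with trapping of the regiodefined C4 enolate as its triflate; at −78 °C the enone reacts before the lactone.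

Step 8
Reactants: 16 (1R,6S,10R)-6,10-dimethyl-4-oxo-10-(trimethylsilyloxy)-3-oxabicyclo[4.4.0]dec-7-en-7-yl trifluoromethanesulfonate
Product: 17 (1R,6S,10R)-7-bromo-6,10-dimethyl-10-(trimethylsilyloxy)-3-oxabicyclo[4.4.0]dec-7-en-4-one
Conditions: Ni(OAc)2·4H2O (10 mol%), 1,5-cyclooctadiene (25 mol%), Zn (20 mol%), LiBr (2 equiv), DMA/THF, 23 °C
Reagents that add atoms: lithium bromide, [Li+].[Br-]
Why: Nickel-catalysed halide exchange of an enol triflate (oxidative addition to zerovalent nickel, triflate/bromide exchange, reductive elimination); no alkyl halide is present yet that could compete.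

Step 9
Reactants: 17 (1R,6S,10R)-7-bromo-6,10-dimethyl-10-(trimethylsilyloxy)-3-oxabicyclo[4.4.0]dec-7-en-4-one
Product: 18 (1R,6S,7S,10R)-7-bromo-6,10-dimethyl-10-(trimethylsilyloxy)-3-oxabicyclo[4.4.0]decan-4-one
Conditions: Co(acac)2 (25 mol%), t-BuOOH, Et3SiH, 1,4-cyclohexadiene, n-PrOH, 23 °C
Reagents that add atoms: none
Why: Hydrogen-atom-transfer hydrogenation of an alkenyl bromide: a cobalt hydride delivers H to C5 and the α-bromo radical at C4 takes H from cyclohexadiene. On the rigid trans-fused bicycle the donor approaches axially from the α face, anti to the axial C3a methyl, so bromine ends equatorial and β (4S).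

Step 10
Reactants: 18 (1R,6S,7S,10R)-7-bromo-6,10-dimethyl-10-(trimethylsilyloxy)-3-oxabicyclo[4.4.0]decan-4-one
Product: 19 2-[(1S,2S,5R,6R)-2-bromo-6-(hydroxymethyl)-1,5-dimethyl-5-(trimethylsilyloxy)cyclohexyl]-N-methoxy-N-methylacetamide
Conditions: MeNH(OMe)·HCl, AlMe3, CH2Cl2, 0 → 23 °C
Reagents that add atoms: N,O-dimethylhydroxylamine hydrochloride, CNOC.Cl
Why: Aminolysis of the lactone by the aluminium amide (Weinreb amide formation) frees C1 as a primary alcohol and leaves C2 as an amide that later gives the aldehyde without over-reduction.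

Step 11
Reactants: 19 2-[(1S,2S,5R,6R)-2-bromo-6-(hydroxymethyl)-1,5-dimethyl-5-(trimethylsilyloxy)cyclohexyl]-N-methoxy-N-methylacetamide
Product: 20 2-[(1S,2S,5R,6S)-2-bromo-6-formyl-1,5-dimethyl-5-(trimethylsilyloxy)cyclohexyl]-N-methoxy-N-methylacetamide
Conditions: Dess–Martin periodinane, NaHCO3, CH2Cl2, 0 → 23 °C
Reagents that add atoms: none
Why: Dess–Martin oxidation of the primary alcohol under buffered, non-basic conditions; C7a is not epimerised and the silyl ether blocks retro-aldol cleavage.

Step 12
Reactants: 21 4-methylpent-1-en-3-one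
Product: 22 tert-butyl(dimethyl)[(4-methylpenta-1,3-dien-3-yl)oxy]silane
Conditions: TBSOTf, Et3N, Et2O, 0 °C
Reagents that add atoms: tert-butyldimethylsilyl triflate, CC(C)(C)[Si](C)(C)OS(=O)(=O)C(F)(F)F
Why: Soft enolisation and O-silylation of the vinyl ketone; the isopropyl methine is the only α-hydrogen, so a single 2-silyloxydiene with the gem-dimethyl terminus is formed.

Step 13
Reactants: 22 tert-butyl(dimethyl)[(4-methylpenta-1,3-dien-3-yl)oxy]silane; 23 (4S)-4-benzyl-3-(prop-2-enoyl)-1,3-oxazolidin-2-one
Product: 24 (4S)-4-benzyl-3-[(1S)-4-(tert-butyldimethylsilyloxy)-5,5-dimethylcyclohex-3-ene-1-carbonyl]-1,3-oxazolidin-2-one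
Conditions: Et2AlCl (1.4 equiv), CH2Cl2, −78 °C
Reagents that add atoms: none
Why: Auxiliary-controlled Lewis-acid Diels–Alder reaction (Evans acrylimide). The 2-silyloxy group directs the dimethyl terminus to the acrylimide β-carbon, so the acyl carbon ends 1,4 to the enol silane and 1,3 to CMe2, and the diene adds to the chelated s-cis acrylimide anti to the benzyl group, giving C1′ (S). A stepwise Mukaiyama–Michael/Michael course would lead to the same adduct.

Step 14
Reactants: 24 (4S)-4-benzyl-3-[(1S)-4-(tert-butyldimethylsilyloxy)-5,5-dimethylcyclohex-3-ene-1-carbonyl]-1,3-oxazolidin-2-one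
Product: 25 (4S)-4-benzyl-3-[(1S)-5,5-dimethyl-4-(trifluoromethylsulfonyloxy)cyclohex-3-ene-1-carbonyl]-1,3-oxazolidin-2-one
Conditions: CsF, PhNTf2, DME, 23 °C
Reagents that add atoms: N-phenylbis(trifluoromethanesulfonimide), O=S(=O)(N(c1ccccc1)S(=O)(=O)C(F)(F)F)C(F)(F)F
Why: Fluoride-induced conversion of the enol silane into the enol triflate without enolate equilibration, so the double bond stays at C4′=C5′.

Step 15
Reactants: 25 (4S)-4-benzyl-3-[(1S)-5,5-dimethyl-4-(trifluoromethylsulfonyloxy)cyclohex-3-ene-1-carbonyl]-1,3-oxazolidin-2-one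
Product: 26 (4S)-4-benzyl-3-[(1S)-4-bromo-5,5-dimethylcyclohex-3-ene-1-carbonyl]-1,3-oxazolidin-2-one
Conditions: Ni(OAc)2·4H2O (10 mol%), 1,5-cyclooctadiene (25 mol%), Zn (20 mol%), LiBr (2 equiv), DMA/THF, 23 °C
Reagents that add atoms: lithium bromide, [Li+].[Br-]
Why: The same nickel-catalysed triflate-to-bromide exchange as in step 8, here on the ring-C enol triflate.

Step 16
Reactants: 26 (4S)-4-benzyl-3-[(1S)-4-bromo-5,5-dimethylcyclohex-3-ene-1-carbonyl]-1,3-oxazolidin-2-one
Product: 27 (4S)-4-benzyl-3-[(1S,4S)-4-bromo-3,3-dimethylcyclohexane-1-carbonyl]-1,3-oxazolidin-2-one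
Conditions: Co(acac)2 (25 mol%), t-BuOOH, Et3SiH, 1,4-cyclohexadiene, n-PrOH, 23 °C
Reagents that add atoms: none
Why: Hydrogen-atom-transfer hydrogenation of the alkenyl bromide as in step 9. The acyl group is equatorial (an axial one would be syn-diaxial to a C3′ methyl), and axial H delivery to the C4′ radical anti to the axial C3′ methyl gives the equatorial bromide, trans to the acyl group, i.e. C4′ (S).

Step 17
Reactants: 27 (4S)-4-benzyl-3-[(1S,4S)-4-bromo-3,3-dimethylcyclohexane-1-carbonyl]-1,3-oxazolidin-2-one
Product: 28 methyl (1S,4S)-4-bromo-3,3-dimethylcyclohexane-1-carboxylate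
Conditions: NaOMe, MeOH, 0 °C
Reagents that add atoms: methanol, CO
Why: Methanolysis of the exocyclic imide carbonyl releases the auxiliary; the equatorial bromide has no anti-periplanar hydrogen, so elimination does not compete at 0 °C.

Step 18
Reactants: 28 methyl (1S,4S)-4-bromo-3,3-dimethylcyclohexane-1-carboxylate
Product: 30 methyl (1R,4S)-4-bromo-3,3-dimethylcyclohexane-1-carboxylate, via lithium ester enolate 29 (not isolated)
Conditions: LiN(i-Pr)2, THF, −78 °C; AcOH, −78 °C; chromatographic separation, recovered 28 resubmitted
Reagents that add atoms: none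
Why: Enolisation erases C1′ and kinetic protonation from the face away from the axial C3′ methyl re-forms it. A cis/trans mixture is expected, because the ring can react with bromine equatorial or axial. The cis ester 30 is separated and the trans ester recycled, so the stereochemical information now rests in the non-epimerisable C4′–Br.

Step 19
Reactants: 30 methyl (1R,4S)-4-bromo-3,3-dimethylcyclohexane-1-carboxylate
Product: 31 [(1R,4S)-4-bromo-3,3-dimethylcyclohexyl]methanol
Conditions: i-Bu2AlH (2.5 equiv), CH2Cl2, −78 → 0 °C; aq. potassium sodium tartrate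
Reagents that add atoms: none
Why: Hydride reduction of the ester to the primary alcohol; the hindered secondary bromide is inert to the aluminium hydride at this temperature.

Step 20
Reactants: 31 [(1R,4S)-4-bromo-3,3-dimethylcyclohexyl]methanol; 32 1-phenyl-1H-tetrazole-5-thiol
Product: 33 5-({[(1R,4S)-4-bromo-3,3-dimethylcyclohexyl]methyl}sulfanyl)-1-phenyl-1H-tetrazole
Conditions: PPh3, DIAD, THF, 0 → 23 °C
Reagents that add atoms: none
Why: Mitsunobu thioetherification of a primary alcohol; the neopentylic secondary bromide does not undergo substitution.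

Step 21
Reactants: 33 5-({[(1R,4S)-4-bromo-3,3-dimethylcyclohexyl]methyl}sulfanyl)-1-phenyl-1H-tetrazole
Product: 34 5-({[(1R,4S)-4-bromo-3,3-dimethylcyclohexyl]methyl}sulfonyl)-1-phenyl-1H-tetrazole
Conditions: (NH4)6Mo7O24·4H2O (10 mol%), 30% H2O2, EtOH, 0 → 23 °C
Reagents that add atoms: hydrogen peroxide, OO
Why: Molybdate-catalysed oxidation of the sulfide to the sulfone, the standard entry to tetrazolyl sulfones for the Julia–Kocienski reaction.

Step 22
Reactants: 20 2-[(1S,2S,5R,6S)-2-bromo-6-formyl-1,5-dimethyl-5-(trimethylsilyloxy)cyclohexyl]-N-methoxy-N-methylacetamide; 34 5-({[(1R,4S)-4-bromo-3,3-dimethylcyclohexyl]methyl}sulfonyl)-1-phenyl-1H-tetrazole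
Product: 35 2-[(1S,2S,5R,6S)-2-bromo-6-[(E)-2-[(1R,4S)-4-bromo-3,3-dimethylcyclohexyl]ethenyl]-1,5-dimethyl-5-(trimethylsilyloxy)cyclohexyl]-N-methoxy-N-methylacetamide
Conditions: KN(SiMe3)2 added to 20 + 34, DME, −60 → 23 °C
Reagents that add atoms: none
Why: Julia–Kocienski olefination under Barbier conditions: the sulfone anion adds to the aldehyde, and Smiles rearrangement with loss of SO2 and the tetrazolone gives the alkene. Phenyltetrazolyl sulfones with a potassium counter-ion in DME favour the E alkene, all the more with two branched partners. The aldehyde is the only carbonyl that competes, since the enone is gone and the Weinreb amide is much less electrophilic.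

Step 23
Reactants: 35 2-[(1S,2S,5R,6S)-2-bromo-6-[(E)-2-[(1R,4S)-4-bromo-3,3-dimethylcyclohexyl]ethenyl]-1,5-dimethyl-5-(trimethylsilyloxy)cyclohexyl]-N-methoxy-N-methylacetamide
Product: 36 2-[(1S,2S,5R,6S)-2-bromo-6-[(E)-2-[(1R,4S)-4-bromo-3,3-dimethylcyclohexyl]ethenyl]-1,5-dimethyl-5-(trimethylsilyloxy)cyclohexyl]acetaldehyde
Conditions: i-Bu2AlH (1.3 equiv), THF, −78 °C; aq. potassium sodium tartrate
Reagents that add atoms: none
Why: Reduction of the Weinreb amide stops at the chelated tetrahedral intermediate, which releases the C2 aldehyde on work-up.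

Step 24
Reactants: 36 2-[(1S,2S,5R,6S)-2-bromo-6-[(E)-2-[(1R,4S)-4-bromo-3,3-dimethylcyclohexyl]ethenyl]-1,5-dimethyl-5-(trimethylsilyloxy)cyclohexyl]acetaldehyde
Product: 37 (1S,2R,3aS,4S,7R,7aS)-4-bromo-1-[(E)-[(4S)-4-bromo-3,3-dimethylcyclohexylidene]methyl]-3a,7-dimethyl-7-(trimethylsilyloxy)octahydro-1H-inden-2-ol
Conditions: Me2AlCl (2 equiv), CH2Cl2, −78 → −20 °C
Reagents that add atoms: none
Why: Lewis-acid-promoted intramolecular carbonyl-ene reaction with the enophile tethered to the alkene terminus, closing the five-membered ring in the exo mode. With C7a–H eclipsing the alkene, C2 reaches the C1 face that puts C8 on the α side; the six-membered hydrogen-transfer array forces oxygen and C8 syn, giving the cis C1/C2 relationship. Suprafacial transfer of the C1′ hydrogen from the (1′R) centre places the CMe2-bearing arm trans to C1, which is the E alkene.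

Step 25
Reactants: 37 (1S,2R,3aS,4S,7R,7aS)-4-bromo-1-[(E)-[(4S)-4-bromo-3,3-dimethylcyclohexylidene]methyl]-3a,7-dimethyl-7-(trimethylsilyloxy)octahydro-1H-inden-2-ol
Product: 38 target
Conditions: HF·pyridine, THF/pyridine, 0 → 23 °C
Reagents that add atoms: none
Why: Fluoride-mediated cleavage of the tertiary trimethylsilyl ether under buffered conditions that leave the bromides and the alkene untouched.

## Compound list

1 | 2-methylfuran | Cc1ccco1 | starting material
2 | 3-methylcyclopent-2-en-1-one | CC1=CC(=O)CC1 | starting material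
3 | (5-methylfuran-2-yl)lithium | [Li]c1ccc(C)o1 | intermediate
4 | dimethyl(5-methylfuran-2-yl)aluminium | C[Al](C)c1ccc(C)o1 | intermediate
5 | (R)-3-methyl-3-(5-methylfuran-2-yl)cyclopentan-1-one | C[C@@]1(c2ccc(C)o2)CCC(=O)C1 | intermediate
6 | potassium (4R)-4-methyl-4-(5-methylfuran-2-yl)cyclopent-1-en-1-olate | C[C@@]1(c2ccc(C)o2)CC=C([O-])C1.[K+] | intermediate
7 | (4R)-2-hydroxy-4-methyl-4-(5-methylfuran-2-yl)cyclopentan-1-one (C2 epimers) | C[C@@]1(c2ccc(C)o2)CC(O)C(=O)C1 | intermediate
8 | methyl (3R)-3-methyl-3-(5-methylfuran-2-yl)-5-oxopentanoate | O=CC[C@](C)(CC(=O)OC)c1ccc(C)o1 | intermediate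
9 | methyl (3R,5Z)-3-methyl-4,7-dioxo-3-(2-oxoethyl)oct-5-enoate | O=CC[C@](C)(CC(=O)OC)C(=O)/C=C\C(C)=O | intermediate
10 | methyl (3S,5Z)-3-[(E)-2-(dibenzylamino)ethenyl]-3-methyl-4,7-dioxooct-5-enoate | C(c1ccccc1)N(Cc1ccccc1)/C=C/[C@](C)(CC(=O)OC)C(=O)/C=C\C(C)=O | intermediate
11 | methyl 2-[(1S,5R,6S)-6-formyl-5-hydroxy-1,5-dimethyl-2-oxocyclohex-3-en-1-yl]acetate | O=C[C@@H]1[C@](C)(O)C=CC(=O)[C@@]1(C)CC(=O)OC | intermediate
12 | methyl 2-[(1S,5R,6R)-5-hydroxy-6-(hydroxymethyl)-1,5-dimethyl-2-oxocyclohex-3-en-1-yl]acetate | OC[C@@H]1[C@](C)(O)C=CC(=O)[C@@]1(C)CC(=O)OC | intermediate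
13 | (1R,6S,10R)-10-hydroxy-6,10-dimethyl-3-oxabicyclo[4.4.0]dec-8-ene-4,7-dione (trans-fused δ-lactone) | C1[C@@H]2[C@](C)(O)C=CC(=O)[C@@]2(C)CC(=O)O1 | intermediate
14 | (1R,6S,10R)-6,10-dimethyl-10-(trimethylsilyloxy)-3-oxabicyclo[4.4.0]dec-8-ene-4,7-dione | C1[C@@H]2[C@](C)(O[Si](C)(C)C)C=CC(=O)[C@@]2(C)CC(=O)O1 | intermediate
15 | lithium C4 enolate of the saturated ketone lactone (lithium 6,10-dimethyl-4-oxo-10-(trimethylsilyloxy)-3-oxabicyclo[4.4.0]dec-7-en-7-olate) | C1[C@@H]2[C@](C)(O[Si](C)(C)C)CC=C([O-])[C@@]2(C)CC(=O)O1.[Li+] | intermediate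
16 | (1R,6S,10R)-6,10-dimethyl-4-oxo-10-(trimethylsilyloxy)-3-oxabicyclo[4.4.0]dec-7-en-7-yl trifluoromethanesulfonate | C1[C@@H]2[C@](C)(O[Si](C)(C)C)CC=C(OS(=O)(=O)C(F)(F)F)[C@@]2(C)CC(=O)O1 | intermediate
17 | (1R,6S,10R)-7-bromo-6,10-dimethyl-10-(trimethylsilyloxy)-3-oxabicyclo[4.4.0]dec-7-en-4-one | C1[C@@H]2[C@](C)(O[Si](C)(C)C)CC=C(Br)[C@@]2(C)CC(=O)O1 | intermediate
18 | (1R,6S,7S,10R)-7-bromo-6,10-dimethyl-10-(trimethylsilyloxy)-3-oxabicyclo[4.4.0]decan-4-one | C1[C@@H]2[C@](C)(O[Si](C)(C)C)CC[C@H](Br)[C@@]2(C)CC(=O)O1 | intermediate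
19 | 2-[(1S,2S,5R,6R)-2-bromo-6-(hydroxymethyl)-1,5-dimethyl-5-(trimethylsilyloxy)cyclohexyl]-N-methoxy-N-methylacetamide | OC[C@@H]1[C@](C)(O[Si](C)(C)C)CC[C@H](Br)[C@@]1(C)CC(=O)N(C)OC | intermediate
20 | 2-[(1S,2S,5R,6S)-2-bromo-6-formyl-1,5-dimethyl-5-(trimethylsilyloxy)cyclohexyl]-N-methoxy-N-methylacetamide | O=C[C@@H]1[C@](C)(O[Si](C)(C)C)CC[C@H](Br)[C@@]1(C)CC(=O)N(C)OC | intermediate
21 | 4-methylpent-1-en-3-one | C=CC(=O)C(C)C | starting material
22 | tert-butyl(dimethyl)[(4-methylpenta-1,3-dien-3-yl)oxy]silane | C=CC(O[Si](C)(C)C(C)(C)C)=C(C)C | intermediate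
23 | (4S)-4-benzyl-3-(prop-2-enoyl)-1,3-oxazolidin-2-one | C=CC(=O)N1[C@@H](Cc2ccccc2)COC1=O | starting material
24 | (4S)-4-benzyl-3-[(1S)-4-(tert-butyldimethylsilyloxy)-5,5-dimethylcyclohex-3-ene-1-carbonyl]-1,3-oxazolidin-2-one | O=C([C@@H]1CC(C)(C)C(O[Si](C)(C)C(C)(C)C)=CC1)N1[C@@H](Cc2ccccc2)COC1=O | intermediate
25 | (4S)-4-benzyl-3-[(1S)-5,5-dimethyl-4-(trifluoromethylsulfonyloxy)cyclohex-3-ene-1-carbonyl]-1,3-oxazolidin-2-one | O=C([C@@H]1CC(C)(C)C(OS(=O)(=O)C(F)(F)F)=CC1)N1[C@@H](Cc2ccccc2)COC1=O | intermediate
26 | (4S)-4-benzyl-3-[(1S)-4-bromo-5,5-dimethylcyclohex-3-ene-1-carbonyl]-1,3-oxazolidin-2-one | O=C([C@@H]1CC(C)(C)C(Br)=CC1)N1[C@@H](Cc2ccccc2)COC1=O | intermediate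
27 | (4S)-4-benzyl-3-[(1S,4S)-4-bromo-3,3-dimethylcyclohexane-1-carbonyl]-1,3-oxazolidin-2-one | O=C([C@@H]1CC(C)(C)[C@@H](Br)CC1)N1[C@@H](Cc2ccccc2)COC1=O | intermediate
28 | methyl (1S,4S)-4-bromo-3,3-dimethylcyclohexane-1-carboxylate (trans) | COC(=O)[C@@H]1CC(C)(C)[C@@H](Br)CC1 | intermediate
29 | lithium enolate of methyl (4S)-4-bromo-3,3-dimethylcyclohexane-1-carboxylate | COC([O-])=C1CC(C)(C)[C@@H](Br)CC1.[Li+] | intermediate
30 | methyl (1R,4S)-4-bromo-3,3-dimethylcyclohexane-1-carboxylate (cis) | COC(=O)[C@H]1CC(C)(C)[C@@H](Br)CC1 | intermediate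
31 | [(1R,4S)-4-bromo-3,3-dimethylcyclohexyl]methanol | OC[C@H]1CC(C)(C)[C@@H](Br)CC1 | intermediate
32 | 1-phenyl-1H-tetrazole-5-thiol | Sc1nnnn1-c1ccccc1 | starting material
33 | 5-({[(1R,4S)-4-bromo-3,3-dimethylcyclohexyl]methyl}sulfanyl)-1-phenyl-1H-tetrazole | c1ccc(cc1)-n1nnnc1SC[C@H]1CC(C)(C)[C@@H](Br)CC1 | intermediate
34 | 5-({[(1R,4S)-4-bromo-3,3-dimethylcyclohexyl]methyl}sulfonyl)-1-phenyl-1H-tetrazole | c1ccc(cc1)-n1nnnc1S(=O)(=O)C[C@H]1CC(C)(C)[C@@H](Br)CC1 | intermediate
35 | 2-[(1S,2S,5R,6S)-2-bromo-6-[(E)-2-[(1R,4S)-4-bromo-3,3-dimethylcyclohexyl]ethenyl]-1,5-dimethyl-5-(trimethylsilyloxy)cyclohexyl]-N-methoxy-N-methylacetamide | CC1(C)C[C@H](/C=C/[C@@H]2[C@](C)(O[Si](C)(C)C)CC[C@H](Br)[C@@]2(C)CC(=O)N(C)OC)CC[C@@H]1Br | intermediate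
36 | 2-[(1S,2S,5R,6S)-2-bromo-6-[(E)-2-[(1R,4S)-4-bromo-3,3-dimethylcyclohexyl]ethenyl]-1,5-dimethyl-5-(trimethylsilyloxy)cyclohexyl]acetaldehyde | CC1(C)C[C@H](/C=C/[C@@H]2[C@](C)(O[Si](C)(C)C)CC[C@H](Br)[C@@]2(C)CC=O)CC[C@@H]1Br | intermediate
37 | (1S,2R,3aS,4S,7R,7aS)-4-bromo-1-[(E)-[(4S)-4-bromo-3,3-dimethylcyclohexylidene]methyl]-3a,7-dimethyl-7-(trimethylsilyloxy)octahydro-1H-inden-2-ol | CC1(C)C/C(=C/[C@@H]2[C@H](O)C[C@]3(C)[C@@H](Br)CC[C@@](C)(O[Si](C)(C)C)[C@@H]23)CC[C@@H]1Br | intermediate
38 | (1S,2R,3aS,4S,7R,7aS)-4-bromo-1-[(E)-[(4S)-4-bromo-3,3-dimethylcyclohexylidene]methyl]-3a,7-dimethyloctahydro-1H-indene-2,7-diol | CC1(C)C/C(=C/[C@@H]2[C@H](O)C[C@]3(C)[C@@H](Br)CC[C@@](C)(O)[C@@H]23)CC[C@@H]1Br | target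

## Step count and least certain steps

Total: 25 steps. Longest linear sequence: 15 steps (steps 1–11, then 22–25). The ring-C branch (steps 12–21) has 10 steps and joins at step 22.

Step 4 (key step).
- What may go wrong: the amine may isomerise the Z-enedione to the E isomer by reversible conjugate addition before the ring closes. The tertiary aldol may dehydrate to a cross-conjugated dienone. Facial selection at C7a rests on the modest size difference between the methyl and the CH2CO2Me arm, so the C7a epimer may form alongside.
- Fallback, from 8 back to 11: the aldehyde is converted with TBSOTf/Et3N into the silyl enol ether F1. The furan, far more reactive towards singlet oxygen than the enol ether, is opened (O2, hν, methylene blue, CH2Cl2, −78 °C; then Me2S) to the enedione enol ether F2. An intramolecular Mukaiyama aldol addition (BF3·OEt2, CH2Cl2, −78 °C) then forms C7–C7a without any amine and gives 11 after aqueous work-up.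

Step 24 (carbonyl-ene closure).
- What may go wrong: the 1,2-disubstituted alkene is a weak ene donor, so the Lewis acid may drive a stepwise cationic course. That would bring capture of the C8 cation by a neighbouring oxygen, hydride shift, and loss of the geometric fidelity that only a concerted hydrogen transfer gives. Ionisation of the tertiary silyl ether is a further risk.

Step 22 (Julia–Kocienski olefination).
- What may go wrong: the aldehyde sits between two fully substituted carbons, so addition of the branched sulfone anion may be slow. Deprotonation at C7a would then compete, followed by epimerisation or β-elimination of the silyloxy group.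
- Fallback, from 31 and 20 back to 35: the alcohol is converted (I2, PPh3, imidazole) into the iodide F3 and then (PPh3, MeCN, 80 °C) into the phosphonium iodide F4. Wittig reaction of F4 (NaN(SiMe3)2, THF, −78 °C) with 20, which tolerates hindrance better, gives mainly the Z alkene F5. Thiyl-radical isomerisation (PhSSPh cat., hν) then converts F5 into the strongly favoured E isomer 35.

Step 13 (Diels–Alder reaction).
- What may go wrong: the diene has a methyl group cis at its reacting terminus and may react slowly. The enol silane may then be cleaved by the Lewis acid, or selectivity may drop at the higher temperature needed.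
- Fallback, from commercial esters to 25: Michael addition of the lithium enolate of methyl isobutyrate to dimethyl 2-methylenepentanedioate gives the triester F6. Dieckmann cyclisation (KOt-Bu) gives the β-keto diester F7, and Krapcho dealkoxycarbonylation (LiCl, wet DMSO, 150 °C) gives the racemic keto ester F8. Hydrolysis gives the keto acid F9, which is attached to (S)-4-benzyloxazolidin-2-one (pivaloyl chloride, Et3N, LiCl). The diastereomers are separated, with the unwanted one recycled by epimerisation at C1′, to give the (1S) keto imide F10. Enolisation with LiN(SiMe3)2 and PhNTf2 returns to 25.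

Step 1 (conjugate addition).
- What may go wrong: transfer of the furyl group from aluminium to copper may be slow compared with methyl transfer, or enantioselectivity with a heteroaryl group may fall below that known for aryl groups.
- Fallback, from 3 back to 5: addition of 3 to 3-ethoxycyclopent-2-en-1-one and acidic work-up gives the furyl enone F11. The other bond to the quaternary carbon is then formed by copper-catalysed asymmetric conjugate addition of AlMe3 (Cu(OTf)2, chiral phosphoramidite ligand, Et2O, −30 °C), with the ligand antipode chosen to give (R)-5.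

## Further compounds

F1 | step 4 | methyl (3S)-5-(tert-butyldimethylsilyloxy)-3-methyl-3-(5-methylfuran-2-yl)pent-4-enoate (E/Z mixture) | CC(C)(C)[Si](C)(C)OC=C[C@](C)(CC(=O)OC)c1ccc(C)o1
F2 | step 4 | methyl (3S,5Z)-3-[2-(tert-butyldimethylsilyloxy)ethenyl]-3-methyl-4,7-dioxooct-5-enoate | CC(C)(C)[Si](C)(C)OC=C[C@](C)(CC(=O)OC)C(=O)/C=C\C(C)=O
F3 | step 22 | [(1R,4S)-4-bromo-3,3-dimethylcyclohexyl]methyl iodide | IC[C@H]1CC(C)(C)[C@@H](Br)CC1
F4 | step 22 | {[(1R,4S)-4-bromo-3,3-dimethylcyclohexyl]methyl}triphenylphosphonium iodide | c1ccc(cc1)[P+](c1ccccc1)(c1ccccc1)C[C@H]1CC(C)(C)[C@@H](Br)CC1.[I-]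
F5 | step 22 | Z isomer of 35 | CC1(C)C[C@H](/C=C\[C@@H]2[C@](C)(O[Si](C)(C)C)CC[C@H](Br)[C@@]2(C)CC(=O)N(C)OC)CC[C@@H]1Br
F6 | step 13 | trimethyl 5-methylhexane-1,3,5-tricarboxylate (racemic) | COC(=O)CCC(CC(C)(C)C(=O)OC)C(=O)OC
F7 | step 13 | dimethyl 5,5-dimethyl-4-oxocyclohexane-1,3-dicarboxylate (racemic, stereoisomer mixture) | COC(=O)C1CC(C(=O)OC)C(=O)C(C)(C)C1
F8 | step 13 | methyl 3,3-dimethyl-4-oxocyclohexane-1-carboxylate (racemic) | COC(=O)C1CCC(=O)C(C)(C)C1
F9 | step 13 | 3,3-dimethyl-4-oxocyclohexane-1-carboxylic acid (racemic) | OC(=O)C1CCC(=O)C(C)(C)C1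
F10 | step 13 | (4S)-4-benzyl-3-[(1S)-3,3-dimethyl-4-oxocyclohexane-1-carbonyl]-1,3-oxazolidin-2-one | O=C([C@@H]1CC(C)(C)C(=O)CC1)N1[C@@H](Cc2ccccc2)COC1=O
F11 | step 1 | 3-(5-methylfuran-2-yl)cyclopent-2-en-1-one | Cc1ccc(o1)C1=CC(=O)CC1
A1 | alternative 1 | bicyclic enone with C3a methyl, C7 triethylsilyloxy and C4 tert-butyldimethylsilyloxy groups (3a,4,5,6,7-substituted tetrahydroinden-2-one) | O=C1C=C2[C@](C)(O[Si](CC)(CC)CC)CC[C@H](O[Si](C)(C)C(C)(C)C)[C@@]2(C)C1
A2 | alternative 2 | methyl 2-[2,2,3-trisubstituted 4-hydroxy-4-methylcyclohexanone]acetate carrying the (E)-2-(4-bromo-3,3-dimethylcyclohexyl)ethenyl group at C7a | CC1(C)C[C@H](/C=C/[C@@H]2[C@](C)(O)CCC(=O)[C@@]2(C)CC(=O)OC)CC[C@@H]1Br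
A3 | alternative 3 | cis-fused γ-lactone enone with C1 methoxycarbonyl group | COC(=O)[C@@H]1C(=O)O[C@]2(C)C=CC(=O)C[C@H]12
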